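## Retrosynthetic overview

1. The last C–C bond is the C15=C15' Wittig olefination between an acetylenic C20 phosphonium salt (ring A half) and a C20 aldehyde that carries the 5,6-diol (ring B half); global desilylation follows.
2. The strategy rests on C9': it bears the C19' methyl and lies between the C7'≡C8' alkyne on ring A and the C10'–C11' single bond, so CH3 and C11' can be added syn across the terminal C9'≡C10' alkyne of a ring A buta-1,3-diyne (methylalumination, then alkenyl–alkenyl coupling with a C11'–C15' dienyl iodide).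
3. The ring A diyne comes from the enol triflate of silylated (4R,6R)-actinol and a silylbutadiynylzinc reagent; the iodide comes from (E)-3-methylpent-2-en-4-yn-1-ol by silylation and hydrozirconation–iodination.
4. The ring B half comes from the same enol triflate: ester, allylic alcohol, anti-epoxide, acid hydrolysis at C5 (sets 5S,6S), aldehyde, then two C5 Horner–Wadsworth–Emmons extensions.
5. No carbocycle is built: both six-membered rings come from ketoisophorone (C3 and C3' set by enzymatic C=C reduction and diastereoselective C=O hydrogenation); the only ring formed is the transient oxirane on ring B.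

Key step: step 9

Remark on numbering: carotenoid locants are used, unprimed for the triol half (ring B) and primed for the acetylenic half (ring A); the target is the all-E (3S,5S,6S,3'R) isomer of the SMILES.

Remark on protecting groups: O3 and O3' are carried as triisopropylsilyl (TIPS) ethers and O15' as a tert-butyldimethylsilyl (TBS) ether, so that the allylic TBS ether can be cleaved alone after the key step and the ring ether survives the aqueous acid of step 16.

Remark on reagent 26: the (E)-phosphonate is assumed; any 2Z olefin isomers from steps 18 and 21 are to be removed by chromatography.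

## Route

Step 1
Reactants: 1 ketoisophorone
Product: 2 (6R)-2,2,6-trimethylcyclohexane-1,4-dione
Conditions: ene-reductase OYE2 (old yellow enzyme 2), NADP+ (cat.), glucose dehydrogenase, D-glucose, phosphate buffer pH 6.5, 30 °C
Reagents that add atoms: none
Why: Biocatalytic asymmetric reduction of the enedione C=C (ene-reductase, trans addition of hydride and proton) should set the methyl-bearing centre as 6R; the slightly acidic buffer limits racemisation of this α-stereocentre.

Step 2
Reactants: 2 (6R)-2,2,6-trimethylcyclohexane-1,4-dione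
Product: 3 (4R,6R)-4-hydroxy-2,2,6-trimethylcyclohexan-1-one
Conditions: H2 (5 bar), Raney Ni, MeOH, rt; crystallisation
Reagents that add atoms: none
Why: Chemo- and diastereoselective heterogeneous hydrogenation of the unhindered C4 ketone; hydrogen should arrive on the equatorial side away from the axial C2 methyl, giving the axial 4-OH trans to the C6 methyl (4R), and the minor cis isomer is removed by crystallisation.

Step 3
Reactants: 3 (4R,6R)-4-hydroxy-2,2,6-trimethylcyclohexan-1-one
Product: 4 (4R,6R)-2,2,6-trimethyl-4-(triisopropylsilyloxy)cyclohexan-1-one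
Conditions: iPr3SiOTf, 2,6-lutidine, CH2Cl2, −78 °C to 0 °C
Reagents that add atoms: triisopropylsilyl trifluoromethanesulfonate CC(C)[Si](OS(=O)(=O)C(F)(F)F)(C(C)C)C(C)C
Why: O-Silylation of the secondary alcohol with a silyl triflate and a hindered base; the hindered ketone is not enolised under these conditions.

Step 4
Reactants: 4 (4R,6R)-2,2,6-trimethyl-4-(triisopropylsilyloxy)cyclohexan-1-one
Product: 6 (4R)-2,6,6-trimethyl-4-(triisopropylsilyloxy)cyclohex-1-en-1-yl trifluoromethanesulfonate, via lithium enolate 5 (not isolated)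
Conditions: LiN(iPr)2, THF, −78 °C to 0 °C; PhNTf2, −78 °C to rt
Reagents that add atoms: N-phenylbis(trifluoromethanesulfonimide) O=S(=O)(N(c1ccccc1)S(=O)(=O)C(F)(F)F)C(F)(F)F
Why: The ketone has a single α-hydrogen, so deprotonation gives one enolate and O-sulfonylation gives the tetrasubstituted enol triflate; the methyl-bearing centre is erased on purpose and the silyloxy centre (C3 and C3' of the target) is untouched.

Step 5
Reactants: 6 enol triflate; 7 1,4-bis(trimethylsilyl)buta-1,3-diyne
Product: 10 (4R)-2,6,6-trimethyl-4-(triisopropylsilyloxy)-1-[4-(trimethylsilyl)buta-1,3-diyn-1-yl]cyclohex-1-ene, via lithium silylbutadiynide 8 (not isolated), via chlorozinc silylbutadiynide 9 (not isolated)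
Conditions: 7, MeLi·LiBr, THF, −78 °C to rt; ZnCl2, THF, 0 °C; then 6, Pd(PPh3)4 (5 mol %), THF, rt to 45 °C
Reagents that add atoms: none
Why: Mono-desilylation of the bis-silyl diyne by MeLi, transmetalation to zinc and Negishi alkynyl–alkenyl coupling with the enol triflate form the C6'–C7' bond, while the remaining C-silyl group masks the diyne terminus.

Step 6
Reactants: 10 ring A silyl diyne
Product: 11 (4R)-1-(buta-1,3-diyn-1-yl)-2,6,6-trimethyl-4-(triisopropylsilyloxy)cyclohex-1-ene
Conditions: K2CO3, MeOH/THF, 0 °C; used at once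
Reagents that add atoms: none
Why: Methanolysis of the alkynyl C–Si bond (protodesilylation) frees the terminal C9'≡C10' alkyne, and the O-silyl ether is far less labile to carbonate.

Step 7
Reactants: 12 (E)-3-methylpent-2-en-4-yn-1-ol
Product: 13 tert-butyldimethyl{[(2E)-3-methylpent-2-en-4-yn-1-yl]oxy}silane
Conditions: tBuMe2SiCl, imidazole, DMF, rt
Reagents that add atoms: tert-butyldimethylsilyl chloride CC(C)(C)[Si](C)(C)Cl
Why: Standard silylation of the primary allylic alcohol removes the acidic O–H before hydrozirconation.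

Step 8
Reactants: 13 silylated enynol
Product: 15 tert-butyl{[(2E,4E)-5-iodo-3-methylpenta-2,4-dien-1-yl]oxy}dimethylsilane, via alkenylzirconocene chloride 14 (not isolated)
Conditions: Cp2Zr(H)Cl, THF, rt, dark; then I2, THF, 0 °C
Reagents that add atoms: iodine II
Why: Hydrozirconation adds Zr–H syn across the terminal alkyne with zirconium on the terminal carbon, and iodinolysis of the C–Zr bond with retention gives the 4E iodide; the 2E alkene of 12 is not touched.

Step 9
Reactants: 11 ring A buta-1,3-diyne; 15 dienyl iodide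
Product: 17 tert-butyl{[(2E,4E,6E)-3,7-dimethyl-9-[(4R)-2,6,6-trimethyl-4-(triisopropylsilyloxy)cyclohex-1-en-1-yl]nona-2,4,6-trien-8-yn-1-yl]oxy}dimethylsilane, via alkenylalane 16 (not isolated)
Conditions: AlMe3 (2.5 equiv), Cp2ZrCl2 (0.25 equiv), ClCH2CH2Cl, 0 °C to rt; volatiles removed in vacuo; then 15, ZnCl2 (0.5 equiv), Pd(PPh3)4 (5 mol %), THF, rt, dark
Reagents that add atoms: trimethylaluminium C[Al](C)C
Why: Cp2ZrCl2 and AlMe3 form a methylzirconocene–aluminate pair whose Zr–CH3 bond adds syn across the terminal C9'≡C10' triple bond with methyl on the internal carbon C9' and the metal on C10', and Zr-to-Al exchange gives the alkenylalane 16. Transmetalation through ZnCl2 to palladium, after oxidative addition of iodide 15 to zerovalent palladium, and reductive elimination then join C10' to C11' with retention at both alkenyl carbons; this is the Negishi zirconium-catalysed carboalumination followed by palladium-catalysed alkenyl–alkenyl coupling, whose closest known substrates are terminal conjugated enynes. No ring is closed and no stereocentre is made; the step forms the C9'–CH3 and C10'–C11' bonds and fixes the 9'E geometry, because methyl and aluminium are cis and C11' takes the place of aluminium. The selectivity needed is terminal over internal alkyne and methyl to C9': the C7'≡C8' alkyne is shielded by the tetrasubstituted C5'=C6' alkene, the C1' gem-dimethyl group and the C5' methyl, and the less hindered terminal carbon takes the metal. Excess AlMe3 is removed before the coupling so that methyl is not transferred to the iodide, and the E,E geometry of 15 is carried over unchanged.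

Step 10
Reactants: 17 bis-silyl C20 ether
Product: 18 (2E,4E,6E)-3,7-dimethyl-9-[(4R)-2,6,6-trimethyl-4-(triisopropylsilyloxy)cyclohex-1-en-1-yl]nona-2,4,6-trien-8-yn-1-ol
Conditions: Bu4NF (1.1 equiv), AcOH (1.1 equiv), THF, 0 °C
Reagents that add atoms: none
Why: Fluoride-mediated desilylation distinguishes the unhindered primary allylic TBS ether from the hindered secondary TIPS ether, and the buffered, non-ionising conditions leave the polyenyne geometry alone.

Step 11
Reactants: 18 acetylenic C20 alcohol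
Product: 19 (4R)-1-[(3E,5E,7E)-9-bromo-3,7-dimethylnona-3,5,7-trien-1-yn-1-yl]-2,6,6-trimethyl-4-(triisopropylsilyloxy)cyclohex-1-ene
Conditions: CBr4, PPh3, CH2Cl2, −30 °C, dark; used at once
Reagents that add atoms: tetrabromomethane BrC(Br)(Br)Br
Why: Appel bromination displaces the alkoxyphosphonium ion at primary C15' by bromide in a bimolecular step, so no free polyenyl cation is formed and there is no rotation about C9'=C10', C11'=C12' or C13'=C14'.

Step 12
Reactants: 19 acetylenic C20 bromide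
Product: 20 [(2E,4E,6E)-3,7-dimethyl-9-[(4R)-2,6,6-trimethyl-4-(triisopropylsilyloxy)cyclohex-1-en-1-yl]nona-2,4,6-trien-8-yn-1-yl]triphenylphosphonium bromide
Conditions: PPh3, EtOAc, rt, dark
Reagents that add atoms: triphenylphosphine c1ccc(cc1)P(c1ccccc1)c1ccccc1
Why: Quaternisation of triphenylphosphine by direct displacement of the primary allylic bromide gives the Wittig salt, which should precipitate from ethyl acetate.

Step 13
Reactants: 6 enol triflate
Product: 21 methyl (4R)-2,6,6-trimethyl-4-(triisopropylsilyloxy)cyclohex-1-ene-1-carboxylate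
Conditions: CO (1 atm), Pd(OAc)2 (5 mol %), PPh3, Et3N, MeOH/DMF, 70 °C
Reagents that add atoms: carbon monoxide [C-]#[O+]; methanol CO
Why: Palladium-catalysed methoxycarbonylation of the enol triflate (oxidative addition, CO insertion, methanolysis of the acylpalladium) installs C7 on C6.

Step 14
Reactants: 21 ring B methyl ester
Product: 22 [(4R)-2,6,6-trimethyl-4-(triisopropylsilyloxy)cyclohex-1-en-1-yl]methanol
Conditions: iBu2AlH, CH2Cl2, −78 °C to 0 °C
Reagents that add atoms: none
Why: 1,2-Reduction of the conjugated ester by the aluminium hydride gives the allylic alcohol that directs the epoxidation.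

Step 15
Reactants: 22 ring B allylic alcohol
Product: 23 [(1R,4S,6R)-2,2,6-trimethyl-4-(triisopropylsilyloxy)-7-oxabicyclo[4.1.0]heptan-1-yl]methanol
Conditions: Ti(OiPr)4, D-(−)-diethyl tartrate, tBuOOH, 4 Å molecular sieves, CH2Cl2, −20 °C
Reagents that add atoms: tert-butyl hydroperoxide CC(C)(C)OO
Why: Katsuki–Sharpless epoxidation under reagent control: the D-(−)-tartrate complex (the one that gives 2R epoxides from simple allylic alcohols) should deliver oxygen to the face of C5=C6 anti to the C3 silyloxy group, setting both oxirane centres.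

Step 16
Reactants: 23 anti-epoxy alcohol
Product: 24 (1S,2R,5S)-2-(hydroxymethyl)-1,3,3-trimethyl-5-(triisopropylsilyloxy)cyclohexane-1,2-diol
Conditions: HClO4 (0.1 M aq), THF, 0 °C
Reagents that add atoms: water O
Why: Acid-catalysed hydrolysis of the 2,3-epoxy alcohol: the hydroxymethyl group disfavours positive charge at C6, so the protonated oxirane should open at tertiary C5 with water entering anti to the leaving oxygen, which inverts C5 (5-OH cis to O3, 5S) and keeps the C6–O bond (6-OH trans to 5-OH).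

Step 17
Reactants: 24 ring B triol
Product: 25 (1S,2S,4S)-1,2-dihydroxy-2,6,6-trimethyl-4-(triisopropylsilyloxy)cyclohexane-1-carbaldehyde
Conditions: IBX (2-iodoxybenzoic acid), DMSO, rt
Reagents that add atoms: none
Why: The hypervalent iodine oxidant converts the primary alcohol into the aldehyde, cannot oxidise the two tertiary alcohols and does not cleave 1,2-diols; the aldehyde has no α-hydrogen and cannot epimerise.

Step 18
Reactants: 25 ring B hydroxy aldehyde; 26 triethyl (2E)-3-methyl-4-phosphonobut-2-enoate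
Product: 28 ethyl (2E,4E)-5-[(1S,2S,4S)-1,2-dihydroxy-2,6,6-trimethyl-4-(triisopropylsilyloxy)cyclohexyl]-3-methylpenta-2,4-dienoate, via lithiated phosphonate 27 (not isolated)
Conditions: 26 (2.2 equiv), LiN(SiMe3)2 (2.0 equiv), THF/DMPU, −78 °C; then 25, −78 °C to 0 °C
Reagents that add atoms: none
Why: Horner–Wadsworth–Emmons olefination with the lithium salt of the stabilised vinylogous phosphonate forms C7=C8 with E selectivity; the lithium counter-ion and the low temperature guard the hindered α-hydroxy aldehyde against base-induced α-ketol rearrangement, and the tertiary hydroxyls at most consume part of the anion, which is used in excess.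

Step 19
Reactants: 28 C15 dienoate
Product: 29 (2E,4E)-5-[(1S,2S,4S)-1,2-dihydroxy-2,6,6-trimethyl-4-(triisopropylsilyloxy)cyclohexyl]-3-methylpenta-2,4-dien-1-ol
Conditions: iBu2AlH (excess), CH2Cl2, −78 °C
Reagents that add atoms: none
Why: 1,2-Reduction of the dienoate to the allylic alcohol; the free hydroxyls only consume hydride.

Step 20
Reactants: 29 C15 dienol
Product: 30 (2E,4E)-5-[(1S,2S,4S)-1,2-dihydroxy-2,6,6-trimethyl-4-(triisopropylsilyloxy)cyclohexyl]-3-methylpenta-2,4-dienal
Conditions: MnO2, CH2Cl2, rt, dark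
Reagents that add atoms: none
Why: MnO2 oxidises only the primary allylic alcohol; the tertiary hydroxyls are inert.

Step 21
Reactants: 30 C15 dienal; 26 triethyl (2E)-3-methyl-4-phosphonobut-2-enoate
Product: 32 ethyl (2E,4E,6E,8E)-9-[(1S,2S,4S)-1,2-dihydroxy-2,6,6-trimethyl-4-(triisopropylsilyloxy)cyclohexyl]-3,7-dimethylnona-2,4,6,8-tetraenoate, via sodium phosphonate anion 31 (not isolated)
Conditions: 26 (2.2 equiv), NaN(SiMe3)2 (2.0 equiv), THF, −78 °C; then 30, −78 °C to 0 °C
Reagents that add atoms: none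
Why: A second Horner–Wadsworth–Emmons olefination forms C11=C12 with E selectivity and brings in C12–C15 with the C13 methyl; the more nucleophilic sodium salt of the phosphonate is chosen here because the conjugated dienal is a weaker electrophile than aldehyde 25 and no longer carries a base-sensitive α-hydroxy aldehyde.

Step 22
Reactants: 32 C20 tetraenoate
Product: 33 (2E,4E,6E,8E)-9-[(1S,2S,4S)-1,2-dihydroxy-2,6,6-trimethyl-4-(triisopropylsilyloxy)cyclohexyl]-3,7-dimethylnona-2,4,6,8-tetraen-1-ol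
Conditions: iBu2AlH (excess), CH2Cl2, −78 °C
Reagents that add atoms: none
Why: 1,2-Reduction of the conjugated ester to the primary allylic alcohol without touching the polyene.

Step 23
Reactants: 33 C20 tetraenol
Product: 34 (2E,4E,6E,8E)-9-[(1S,2S,4S)-1,2-dihydroxy-2,6,6-trimethyl-4-(triisopropylsilyloxy)cyclohexyl]-3,7-dimethylnona-2,4,6,8-tetraenal
Conditions: MnO2, CH2Cl2, rt, dark
Reagents that add atoms: none
Why: Selective allylic oxidation of the primary alcohol by MnO2 gives the C20 aldehyde for the final olefination.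

Step 24
Reactants: 20 acetylenic C20 phosphonium bromide; 34 C20 aldehyde
Product: 36 3,3'-bis-O-(triisopropylsilyl)-(3S,5S,6S,3'R)-7',8'-didehydro-5,6-dihydro-β,β-carotene-3,5,6,3'-tetrol, via phosphorus ylide 35 (not isolated)
Conditions: NaOMe, MeOH/CH2Cl2, 0 °C to rt, argon, dark; base added to the mixture of 20 and 34
Reagents that add atoms: none
Why: Wittig olefination with the polyenyl ylide generated in the presence of the aldehyde forms C15=C15'; the short lifetime of the ylide limits rotation about C13'=C14' and C9'=C10', and any 15Z isomer is to be separated by chromatography, not equilibrated.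

Step 25
Reactants: 36 bis-silyl tetrol
Product: 37 (3S,5S,6S,3'R)-7',8'-didehydro-5,6-dihydro-β,β-carotene-3,5,6,3'-tetrol (target CNP0160593.1)
Conditions: Bu4NF, THF, rt, dark
Reagents that add atoms: none
Why: Fluoride cleaves both secondary TIPS ethers without acid, heat or light, so the four stereocentres and the all-E chain with the labile 9'E bond are kept.

## Compound list

1 | ketoisophorone (2,6,6-trimethylcyclohex-2-ene-1,4-dione) | CC1=CC(=O)CC(C)(C)C1=O | starting material
2 | (6R)-2,2,6-trimethylcyclohexane-1,4-dione | C[C@@H]1CC(=O)CC(C)(C)C1=O | intermediate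
3 | (4R,6R)-4-hydroxy-2,2,6-trimethylcyclohexan-1-one | C[C@@H]1C[C@@H](O)CC(C)(C)C1=O | intermediate
4 | (4R,6R)-2,2,6-trimethyl-4-(triisopropylsilyloxy)cyclohexan-1-one | C[C@@H]1C[C@@H](O[Si](C(C)C)(C(C)C)C(C)C)CC(C)(C)C1=O | intermediate
5 | lithium (4R)-2,6,6-trimethyl-4-(triisopropylsilyloxy)cyclohex-1-en-1-olate | CC1=C(O[Li])C(C)(C)C[C@H](O[Si](C(C)C)(C(C)C)C(C)C)C1 | intermediate
6 | (4R)-2,6,6-trimethyl-4-(triisopropylsilyloxy)cyclohex-1-en-1-yl trifluoromethanesulfonate | CC1=C(OS(=O)(=O)C(F)(F)F)C(C)(C)C[C@H](O[Si](C(C)C)(C(C)C)C(C)C)C1 | intermediate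
7 | 1,4-bis(trimethylsilyl)buta-1,3-diyne | C[Si](C)(C)C#CC#C[Si](C)(C)C | starting material
8 | lithium 4-(trimethylsilyl)buta-1,3-diyn-1-ide | [Li]C#CC#C[Si](C)(C)C | intermediate
9 | chloro[4-(trimethylsilyl)buta-1,3-diyn-1-yl]zinc | Cl[Zn]C#CC#C[Si](C)(C)C | intermediate
10 | (4R)-2,6,6-trimethyl-4-(triisopropylsilyloxy)-1-[4-(trimethylsilyl)buta-1,3-diyn-1-yl]cyclohex-1-ene | CC1=C(C#CC#C[Si](C)(C)C)C(C)(C)C[C@H](O[Si](C(C)C)(C(C)C)C(C)C)C1 | intermediate
11 | (4R)-1-(buta-1,3-diyn-1-yl)-2,6,6-trimethyl-4-(triisopropylsilyloxy)cyclohex-1-ene | CC1=C(C#CC#C)C(C)(C)C[C@H](O[Si](C(C)C)(C(C)C)C(C)C)C1 | intermediate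
12 | (E)-3-methylpent-2-en-4-yn-1-ol | C#C/C(C)=C/CO | starting material
13 | tert-butyldimethyl{[(2E)-3-methylpent-2-en-4-yn-1-yl]oxy}silane | C#C/C(C)=C/CO[Si](C)(C)C(C)(C)C | intermediate
14 | chlorobis(cyclopentadienyl)[(1E,3E)-5-(tert-butyldimethylsilyloxy)-3-methylpenta-1,3-dien-1-yl]zirconium | C[Si](C)(OC/C=C(C)/C=C/[Zr](Cl)(C1C=CC=C1)C1C=CC=C1)C(C)(C)C | intermediate
15 | tert-butyl{[(2E,4E)-5-iodo-3-methylpenta-2,4-dien-1-yl]oxy}dimethylsilane | I/C=C/C(C)=C/CO[Si](C)(C)C(C)(C)C | intermediate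
16 | dimethyl{(1E)-2-methyl-4-[(4R)-2,6,6-trimethyl-4-(triisopropylsilyloxy)cyclohex-1-en-1-yl]but-1-en-3-yn-1-yl}aluminium | CC1=C(C#C/C(C)=C/[Al](C)C)C(C)(C)C[C@H](O[Si](C(C)C)(C(C)C)C(C)C)C1 | intermediate
17 | tert-butyl{[(2E,4E,6E)-3,7-dimethyl-9-[(4R)-2,6,6-trimethyl-4-(triisopropylsilyloxy)cyclohex-1-en-1-yl]nona-2,4,6-trien-8-yn-1-yl]oxy}dimethylsilane | CC1=C(C#C/C(C)=C/C=C/C(C)=C/CO[Si](C)(C)C(C)(C)C)C(C)(C)C[C@H](O[Si](C(C)C)(C(C)C)C(C)C)C1 | intermediate
18 | (2E,4E,6E)-3,7-dimethyl-9-[(4R)-2,6,6-trimethyl-4-(triisopropylsilyloxy)cyclohex-1-en-1-yl]nona-2,4,6-trien-8-yn-1-ol | CC1=C(C#C/C(C)=C/C=C/C(C)=C/CO)C(C)(C)C[C@H](O[Si](C(C)C)(C(C)C)C(C)C)C1 | intermediate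
19 | (4R)-1-[(3E,5E,7E)-9-bromo-3,7-dimethylnona-3,5,7-trien-1-yn-1-yl]-2,6,6-trimethyl-4-(triisopropylsilyloxy)cyclohex-1-ene | CC1=C(C#C/C(C)=C/C=C/C(C)=C/CBr)C(C)(C)C[C@H](O[Si](C(C)C)(C(C)C)C(C)C)C1 | intermediate
20 | [(2E,4E,6E)-3,7-dimethyl-9-[(4R)-2,6,6-trimethyl-4-(triisopropylsilyloxy)cyclohex-1-en-1-yl]nona-2,4,6-trien-8-yn-1-yl]triphenylphosphonium bromide | CC1=C(C#C/C(C)=C/C=C/C(C)=C/C[P+](c2ccccc2)(c2ccccc2)c2ccccc2)C(C)(C)C[C@H](O[Si](C(C)C)(C(C)C)C(C)C)C1.[Br-] | intermediate
21 | methyl (4R)-2,6,6-trimethyl-4-(triisopropylsilyloxy)cyclohex-1-ene-1-carboxylate | CC1=C(C(=O)OC)C(C)(C)C[C@H](O[Si](C(C)C)(C(C)C)C(C)C)C1 | intermediate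
22 | [(4R)-2,6,6-trimethyl-4-(triisopropylsilyloxy)cyclohex-1-en-1-yl]methanol | CC1=C(CO)C(C)(C)C[C@H](O[Si](C(C)C)(C(C)C)C(C)C)C1 | intermediate
23 | [(1R,4S,6R)-2,2,6-trimethyl-4-(triisopropylsilyloxy)-7-oxabicyclo[4.1.0]heptan-1-yl]methanol (5,6-epoxide anti to O3) | OC[C@]12C(C)(C)C[C@H](O[Si](C(C)C)(C(C)C)C(C)C)C[C@@]1(C)O2 | intermediate
24 | (1S,2R,5S)-2-(hydroxymethyl)-1,3,3-trimethyl-5-(triisopropylsilyloxy)cyclohexane-1,2-diol | OC[C@]1(O)C(C)(C)C[C@H](O[Si](C(C)C)(C(C)C)C(C)C)C[C@]1(C)O | intermediate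
25 | (1S,2S,4S)-1,2-dihydroxy-2,6,6-trimethyl-4-(triisopropylsilyloxy)cyclohexane-1-carbaldehyde | O=C[C@]1(O)C(C)(C)C[C@H](O[Si](C(C)C)(C(C)C)C(C)C)C[C@]1(C)O | intermediate
26 | triethyl (2E)-3-methyl-4-phosphonobut-2-enoate | CCOC(=O)/C=C(C)/CP(=O)(OCC)OCC | starting material
27 | lithium salt of the C4 carbanion of 26 | [Li+].CCOC(=O)/C=C(C)/[CH-]P(=O)(OCC)OCC | intermediate
28 | ethyl (2E,4E)-5-[(1S,2S,4S)-1,2-dihydroxy-2,6,6-trimethyl-4-(triisopropylsilyloxy)cyclohexyl]-3-methylpenta-2,4-dienoate | CCOC(=O)/C=C(C)/C=C/[C@]1(O)C(C)(C)C[C@H](O[Si](C(C)C)(C(C)C)C(C)C)C[C@]1(C)O | intermediate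
29 | (2E,4E)-5-[(1S,2S,4S)-1,2-dihydroxy-2,6,6-trimethyl-4-(triisopropylsilyloxy)cyclohexyl]-3-methylpenta-2,4-dien-1-ol | OC/C=C(C)/C=C/[C@]1(O)C(C)(C)C[C@H](O[Si](C(C)C)(C(C)C)C(C)C)C[C@]1(C)O | intermediate
30 | (2E,4E)-5-[(1S,2S,4S)-1,2-dihydroxy-2,6,6-trimethyl-4-(triisopropylsilyloxy)cyclohexyl]-3-methylpenta-2,4-dienal | O=C/C=C(C)/C=C/[C@]1(O)C(C)(C)C[C@H](O[Si](C(C)C)(C(C)C)C(C)C)C[C@]1(C)O | intermediate
31 | sodium salt of the C4 carbanion of 26 | [Na+].CCOC(=O)/C=C(C)/[CH-]P(=O)(OCC)OCC | intermediate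
32 | ethyl (2E,4E,6E,8E)-9-[(1S,2S,4S)-1,2-dihydroxy-2,6,6-trimethyl-4-(triisopropylsilyloxy)cyclohexyl]-3,7-dimethylnona-2,4,6,8-tetraenoate | CCOC(=O)/C=C(C)/C=C/C=C(C)/C=C/[C@]1(O)C(C)(C)C[C@H](O[Si](C(C)C)(C(C)C)C(C)C)C[C@]1(C)O | intermediate
33 | (2E,4E,6E,8E)-9-[(1S,2S,4S)-1,2-dihydroxy-2,6,6-trimethyl-4-(triisopropylsilyloxy)cyclohexyl]-3,7-dimethylnona-2,4,6,8-tetraen-1-ol | OC/C=C(C)/C=C/C=C(C)/C=C/[C@]1(O)C(C)(C)C[C@H](O[Si](C(C)C)(C(C)C)C(C)C)C[C@]1(C)O | intermediate
34 | (2E,4E,6E,8E)-9-[(1S,2S,4S)-1,2-dihydroxy-2,6,6-trimethyl-4-(triisopropylsilyloxy)cyclohexyl]-3,7-dimethylnona-2,4,6,8-tetraenal | O=C/C=C(C)/C=C/C=C(C)/C=C/[C@]1(O)C(C)(C)C[C@H](O[Si](C(C)C)(C(C)C)C(C)C)C[C@]1(C)O | intermediate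
35 | triphenylphosphonium ylide of 20 (C15' ylide) | CC1=C(C#C/C(C)=C/C=C/C(C)=C/C=P(c2ccccc2)(c2ccccc2)c2ccccc2)C(C)(C)C[C@H](O[Si](C(C)C)(C(C)C)C(C)C)C1 | intermediate
36 | 3,3'-bis-O-(triisopropylsilyl)-(3S,5S,6S,3'R)-7',8'-didehydro-5,6-dihydro-β,β-carotene-3,5,6,3'-tetrol | CC1=C(C#C/C(C)=C/C=C/C(C)=C/C=C/C=C(C)/C=C/C=C(C)/C=C/[C@]2(O)C(C)(C)C[C@H](O[Si](C(C)C)(C(C)C)C(C)C)C[C@]2(C)O)C(C)(C)C[C@H](O[Si](C(C)C)(C(C)C)C(C)C)C1 | intermediate
37 | (3S,5S,6S,3'R)-7',8'-didehydro-5,6-dihydro-β,β-carotene-3,5,6,3'-tetrol (CNP0160593.1) | CC1=C(C#C/C(C)=C/C=C/C(C)=C/C=C/C=C(C)/C=C/C=C(C)/C=C/[C@]2(O)C(C)(C)C[C@H](O)C[C@]2(C)O)C(C)(C)C[C@H](O)C1 | target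

## Step count and risks

Total step count: 25. Longest linear sequence: 17 steps (steps 1–4, 13–23, 24, 25).

Steps most likely to fail:

1. Step 9 (key step). What may go wrong: deprotonation of the acidic diyne C–H by AlMe3 instead of carbometalation, addition with the wrong regiochemistry or to both triple bonds, or methyl transfer to the iodide during coupling. Fallback, from triflate 6 and enynol 12, returning at alcohol 18: Sonogashira coupling of 6 with 12 (Pd(PPh3)4, CuI, iPr2NH) would give the ring A dienynol F1, whose 9'E bond is that of commercial 12 and is never made by carbometalation. MnO2 oxidation would give the enynal F2, Horner–Wadsworth–Emmons reaction with the lithium anion 27 (from 26 and LiN(SiMe3)2, as in step 18) would form C11'=C12' and give the trienynoate F3, and iBu2AlH reduction of F3 gives 18.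

2. Step 16. What may go wrong: water attacking C6 instead of C5 (giving the 5R,6R diol), partial retention at C5 through a free cation, or semipinacol rearrangement and elimination of the tetrasubstituted oxirane. Fallback, from allylic alcohol 22, returning at triol 24: Sharpless epoxidation of 22 with L-(+)-diethyl tartrate would give the syn-epoxy alcohol F4. Warming F4 with aqueous NaOH in tert-butanol should bring about a Payne rearrangement, in which the C7 alkoxide displaces the oxirane oxygen at C6 with inversion, to the spiro-oxirane F5. Hydroxide then opens F5 at the primary C7 and gives 24; here the C5–O bond is never broken and C6 is inverted intramolecularly.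

3. Step 24. What may go wrong: formation of the 15Z olefin and loss of 13'E or 9'E geometry in the delocalised ylide, which cannot be corrected afterwards because equilibration would move the 9'E bond. Fallback, from bromide 19 and aldehyde 34, returning at 36: Michaelis–Arbuzov reaction of 19 with P(OEt)3 would give the diethyl phosphonate F6, and Horner–Wadsworth–Emmons reaction of its potassium anion (KOtBu, THF, −30 °C) with 34 should form C15=C15' with high E selectivity and give 36.

Further compounds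

F1 | step 9 | (2E)-3-methyl-5-[(4R)-2,6,6-trimethyl-4-(triisopropylsilyloxy)cyclohex-1-en-1-yl]pent-2-en-4-yn-1-ol | CC1=C(C#C/C(C)=C/CO)C(C)(C)C[C@H](O[Si](C(C)C)(C(C)C)C(C)C)C1
F2 | step 9 | (2E)-3-methyl-5-[(4R)-2,6,6-trimethyl-4-(triisopropylsilyloxy)cyclohex-1-en-1-yl]pent-2-en-4-ynal | CC1=C(C#C/C(C)=C/C=O)C(C)(C)C[C@H](O[Si](C(C)C)(C(C)C)C(C)C)C1
F3 | step 9 | ethyl (2E,4E,6E)-3,7-dimethyl-9-[(4R)-2,6,6-trimethyl-4-(triisopropylsilyloxy)cyclohex-1-en-1-yl]nona-2,4,6-trien-8-ynoate | CC1=C(C#C/C(C)=C/C=C/C(C)=C/C(=O)OCC)C(C)(C)C[C@H](O[Si](C(C)C)(C(C)C)C(C)C)C1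
F4 | step 16 | [(1S,4S,6S)-2,2,6-trimethyl-4-(triisopropylsilyloxy)-7-oxabicyclo[4.1.0]heptan-1-yl]methanol (5,6-epoxide syn to O3) | OC[C@@]12C(C)(C)C[C@H](O[Si](C(C)C)(C(C)C)C(C)C)C[C@]1(C)O2
F5 | step 16 | (3R,4S,6S)-4,8,8-trimethyl-6-(triisopropylsilyloxy)-1-oxaspiro[2.5]octan-4-ol | C1O[C@]12C(C)(C)C[C@H](O[Si](C(C)C)(C(C)C)C(C)C)C[C@]2(C)O
F6 | step 24 | diethyl [(2E,4E,6E)-3,7-dimethyl-9-[(4R)-2,6,6-trimethyl-4-(triisopropylsilyloxy)cyclohex-1-en-1-yl]nona-2,4,6-trien-8-yn-1-yl]phosphonate | CC1=C(C#C/C(C)=C/C=C/C(C)=C/CP(=O)(OCC)OCC)C(C)(C)C[C@H](O[Si](C(C)C)(C(C)C)C(C)C)C1
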